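A direct plan would keep every hydroxyl as a benzyl ether and form each diaryl ether from a hindered 2,6-dioxygenated phenoxide and an aryl halide, boronic acid or fluoro aldehyde.
Ring A would be grown de novo on the aryloxyacetate A1 (dianion Claisen condensation, pyranone, Dieckmann aromatisation) to give the two-ring phenol A2; SNAr on a fluoro aldehyde and Dakin oxidation would add ring C (three-ring phenol A3).
An Ullmann coupling of A3 with the two-ring aryl iodide A4 and a twelvefold hydrogenolysis would finish.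
Weak point 1: the de novo construction of ring A, a long linear run of C–C bond formations with a MOM group put on and taken off and a bromide turned into a phenol, all to make one diaryl ether beside a trioxygenated ring that can be bought.
Weak point 2: the late Ullmann coupling of A3, a di-ortho-substituted and easily oxidised phenol, with the electron-rich iodide A4 at the most valuable stage.
Weak point 3: the halogen exchange and metalation–borylation–oxidation steps that only adjust functional groups and build nothing.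

**Retrosynthetic overview**
Feature used: ring C carries three neighbouring oxygens, O–ring B at C1, O–ring D at C2 and OH at C3; C2–O is the most crowded ether bond of the molecule.
Key disconnection: C2(ring C)–O(ring D), formed last by rhodium-carbenoid O–H insertion of the unhindered two-ring phenol 5 (rings D–E) into the three-ring o-quinone diazide 15; C2 is the electrophile, the reverse of a copper coupling, and the diazide oxygen returns as the free C3–OH of the target.
Ring C is built around one nitro group: both ortho fluorides of 1,3-difluoro-5-methoxy-2-nitrobenzene are displaced (ring B phenoxide at C1, benzyl oxide at C3), then the nitro group at C2 is turned into the diazo group.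
The arms A–B and D–E come in two steps each from commercial methyl ethers: C–O coupling, then Dakin oxidation of a formyl group used as a latent hydroxyl.
No ring is made de novo, no hindered phenol is arylated late, and there is no halogen–metal traffic; the ether bonds form in the order D–E and A–B, then B–C, then C–D.

Key step: step 8

Remark: rings are lettered A (2-aryloxyphloroglucinol end) to E (3,4,5-trihydroxyphenyl end); 15 is drawn as the diazo ketone form of the 2-diazoniophenolate; the target is achiral, so no stereocentre has to be set.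

Step 1
Reactants: 1 4-hydroxy-3,5-dimethoxybenzaldehyde (syringaldehyde); 2 (3,4,5-trimethoxyphenyl)boronic acid
Product: 3 3,5-dimethoxy-4-(3,4,5-trimethoxyphenoxy)benzaldehyde
Conditions: 2 (2 equiv), Cu(OAc)2 (1.0 equiv), pyridine (5 equiv), 4 Å MS, CH2Cl2, dry air, rt, 48 h
Reagents that add atoms: none
Why: Chan–Lam oxidative O-arylation runs at room temperature, accepts di-ortho-substituted and electron-poor phenols, leaves the formyl group alone, and air re-oxidises copper so that Cu(OAc)2 is returned.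

Step 2
Reactants: 3 3,5-dimethoxy-4-(3,4,5-trimethoxyphenoxy)benzaldehyde
Product: 5 3,5-dimethoxy-4-(3,4,5-trimethoxyphenoxy)phenol, via aryl formate 4 (not isolated)
Conditions: mCPBA (1.4 equiv), CH2Cl2, 0 °C → rt; aq. Na2S2O3 wash; then K2CO3 (0.2 equiv), MeOH, rt
Reagents that add atoms: mCPBA, OOC(=O)c1cccc(Cl)c1
Why: Baeyer–Villiger (Dakin-type) oxidation, in which the aryl group para to the aryloxy donor migrates in preference to hydrogen and mild methanolysis of the formate frees the unhindered para phenol of ring D.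

Step 3
Reactants: 6 2,4,6-trimethoxyphenol; 7 4-bromo-2,6-dimethoxybenzaldehyde
Product: 8 2,6-dimethoxy-4-(2,4,6-trimethoxyphenoxy)benzaldehyde
Conditions: 6 (1.3 equiv), CuI (10 mol %), picolinic acid (20 mol %), K3PO4 (2 equiv), DMSO, 90 °C, Ar
Reagents that add atoms: none
Why: Ligand-accelerated Ullmann diaryl ether coupling, in which the bromide is activated by the para formyl group and has only hydrogens beside it, the picolinic acid system tolerates 2,6-disubstituted phenols, and argon protects the electron-rich phenoxide.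

Step 4
Reactants: 8 2,6-dimethoxy-4-(2,4,6-trimethoxyphenoxy)benzaldehyde
Product: 10 2,6-dimethoxy-4-(2,4,6-trimethoxyphenoxy)phenol, via aryl formate 9 (not isolated)
Conditions: mCPBA (1.4 equiv), CH2Cl2, 0 °C → rt; aq. Na2S2O3 wash; then K2CO3 (0.2 equiv), MeOH, rt, Ar
Reagents that add atoms: mCPBA, OOC(=O)c1cccc(Cl)c1
Why: Baeyer–Villiger (Dakin-type) oxidation of a 2,6-dimethoxybenzaldehyde, whose doubly ortho-donated aryl group migrates readily, so that the formyl group ends as the central hydroxyl of ring B.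

Step 5
Reactants: 10 2,6-dimethoxy-4-(2,4,6-trimethoxyphenoxy)phenol; 11 1,3-difluoro-5-methoxy-2-nitrobenzene
Product: 12 1-[2,6-dimethoxy-4-(2,4,6-trimethoxyphenoxy)phenoxy]-3-fluoro-5-methoxy-2-nitrobenzene
Conditions: 11 (2.5 equiv, excess recovered), K2CO3 (1.5 equiv), DMF, rt → 40 °C, Ar
Reagents that add atoms: none
Why: SNAr at a fluoride ortho to the nitro group, which is fast even for a 2,6-dimethoxyphenoxide; the two fluorides are equivalent, so there is no regiochemical question, and the new aryloxy group slows the second substitution, so that an excess of 11 stops the reaction at the monoether.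

Step 6
Reactants: 12 1-[2,6-dimethoxy-4-(2,4,6-trimethoxyphenoxy)phenoxy]-3-fluoro-5-methoxy-2-nitrobenzene
Product: 13 1-(benzyloxy)-3-[2,6-dimethoxy-4-(2,4,6-trimethoxyphenoxy)phenoxy]-5-methoxy-2-nitrobenzene
Conditions: BnOH (1.2 equiv), NaH (1.2 equiv), THF, 0 °C → rt
Reagents that add atoms: benzyl alcohol, OCc1ccccc1
Why: Second SNAr at the remaining ortho fluoride with the small, strong benzyl oxide nucleophile, fluoride being a far better nucleofuge than the aryloxy group on the other side of the nitro group.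

Step 7
Reactants: 13 1-(benzyloxy)-3-[2,6-dimethoxy-4-(2,4,6-trimethoxyphenoxy)phenoxy]-5-methoxy-2-nitrobenzene
Product: 15 6-diazo-5-[2,6-dimethoxy-4-(2,4,6-trimethoxyphenoxy)phenoxy]-3-methoxycyclohexa-2,4-dien-1-one, via aminophenol 14 (not isolated)
Conditions: H2 (1 atm), 10 % Pd/C, AcOH (2 equiv), EtOAc–MeOH 1:1, rt; filter under Ar; then t-BuONO (1.3 equiv), 0 °C, dark; aq. NaHCO3 wash
Reagents that add atoms: tert-butyl nitrite, CC(C)(C)ON=O
Why: Catalytic hydrogenation reduces the nitro group and cleaves the benzyl ether in one operation, and diazotisation of the resulting o-aminophenol (kept as its acetate salt under argon) gives the o-quinone diazide, the classical entry to this class, while the diaryl ethers are inert to both operations.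

Step 8
Reactants: 15 6-diazo-5-[2,6-dimethoxy-4-(2,4,6-trimethoxyphenoxy)phenoxy]-3-methoxycyclohexa-2,4-dien-1-one; 5 3,5-dimethoxy-4-(3,4,5-trimethoxyphenoxy)phenol
Product: 16 3-[2,6-dimethoxy-4-(2,4,6-trimethoxyphenoxy)phenoxy]-2-[3,5-dimethoxy-4-(3,4,5-trimethoxyphenoxy)phenoxy]-5-methoxyphenol
Conditions: 5 (2.0 equiv, excess recovered), Rh2(OAc)4 (3 mol %), 1,2-dichloroethane, 70 °C, Ar, dark; 15 added over 4 h
Reagents that add atoms: none
Why: Dirhodium tetraacetate should expel N2 from 15 to give a rhodium-bound quinoid carbene at C2 of ring C; the phenolic oxygen of 5 adds to this electrophilic carbon, and proton transfer from the oxonium ylide to the neighbouring carbonyl oxygen (net O–H insertion) rearomatises ring C, so the most crowded ether bond forms without a hindered nucleophile. The closest known reaction type is the rhodium-carbenoid O–H insertion of phenols and alcohols into diazo carbonyl compounds, quinone diazides included. No ring is closed and no stereocentre is formed. The step needs ipso selectivity, which is fixed because the new bond can only form at the diazo carbon, the one that carried the nitro group. It also needs O–H insertion to win over Wolff ring contraction, over attack by the ring carbons of 5 and over capture by a methoxy oxygen of ring B; metal catalysis in the dark at moderate temperature, neutral conditions, an excess of 5 and slow addition of 15 should secure this. The carbonyl oxygen of 15 returns as the C3 hydroxyl of ring C, which the target carries free, so no protecting-group step follows.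

Step 9
Reactants: 16 3-[2,6-dimethoxy-4-(2,4,6-trimethoxyphenoxy)phenoxy]-2-[3,5-dimethoxy-4-(3,4,5-trimethoxyphenoxy)phenoxy]-5-methoxyphenol
Product: 17 CNP0227069.0
Conditions: BBr3 (1 M in CH2Cl2, 25 equiv), CH2Cl2, −78 °C → rt, Ar; ice-water quench at 0 °C; EtOAc; Sephadex LH-20 (MeOH) under Ar
Reagents that add atoms: none
Why: Lewis-acid demethylation with BBr3 cleaves all eleven aryl methyl ethers by bromide attack on the O-methyl group of the borane adduct and leaves the four diaryl ether bonds alone, while the cold aqueous quench and work-up under argon protect the oxidisable polyphenol.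

**Compound list**
1 | 4-hydroxy-3,5-dimethoxybenzaldehyde (syringaldehyde) | COc1cc(C=O)cc(OC)c1O | starting material
2 | (3,4,5-trimethoxyphenyl)boronic acid | COc1cc(B(O)O)cc(OC)c1OC | starting material
3 | 3,5-dimethoxy-4-(3,4,5-trimethoxyphenoxy)benzaldehyde | COc1cc(C=O)cc(OC)c1Oc1cc(OC)c(OC)c(OC)c1 | intermediate
4 | 3,5-dimethoxy-4-(3,4,5-trimethoxyphenoxy)phenyl formate | COc1cc(OC=O)cc(OC)c1Oc1cc(OC)c(OC)c(OC)c1 | intermediate
5 | 3,5-dimethoxy-4-(3,4,5-trimethoxyphenoxy)phenol (rings D–E) | COc1cc(O)cc(OC)c1Oc1cc(OC)c(OC)c(OC)c1 | intermediate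
6 | 2,4,6-trimethoxyphenol | COc1cc(OC)c(O)c(OC)c1 | starting material
7 | 4-bromo-2,6-dimethoxybenzaldehyde | COc1cc(Br)cc(OC)c1C=O | starting material
8 | 2,6-dimethoxy-4-(2,4,6-trimethoxyphenoxy)benzaldehyde | COc1cc(OC)c(Oc2cc(OC)c(C=O)c(OC)c2)c(OC)c1 | intermediate
9 | 2,6-dimethoxy-4-(2,4,6-trimethoxyphenoxy)phenyl formate | COc1cc(OC)c(Oc2cc(OC)c(OC=O)c(OC)c2)c(OC)c1 | intermediate
10 | 2,6-dimethoxy-4-(2,4,6-trimethoxyphenoxy)phenol (rings A–B) | COc1cc(OC)c(Oc2cc(OC)c(O)c(OC)c2)c(OC)c1 | intermediate
11 | 1,3-difluoro-5-methoxy-2-nitrobenzene | COc1cc(F)c([N+](=O)[O-])c(F)c1 | starting material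
12 | 1-[2,6-dimethoxy-4-(2,4,6-trimethoxyphenoxy)phenoxy]-3-fluoro-5-methoxy-2-nitrobenzene | COc1cc(F)c([N+](=O)[O-])c(Oc2c(OC)cc(Oc3c(OC)cc(OC)cc3OC)cc2OC)c1 | intermediate
13 | 1-(benzyloxy)-3-[2,6-dimethoxy-4-(2,4,6-trimethoxyphenoxy)phenoxy]-5-methoxy-2-nitrobenzene | COc1cc(OCc2ccccc2)c([N+](=O)[O-])c(Oc2c(OC)cc(Oc3c(OC)cc(OC)cc3OC)cc2OC)c1 | intermediate
14 | 2-amino-3-[2,6-dimethoxy-4-(2,4,6-trimethoxyphenoxy)phenoxy]-5-methoxyphenol | COc1cc(O)c(N)c(Oc2c(OC)cc(Oc3c(OC)cc(OC)cc3OC)cc2OC)c1 | intermediate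
15 | 6-diazo-5-[2,6-dimethoxy-4-(2,4,6-trimethoxyphenoxy)phenoxy]-3-methoxycyclohexa-2,4-dien-1-one | COC1=CC(=O)C(=[N+]=[N-])C(Oc2c(OC)cc(Oc3c(OC)cc(OC)cc3OC)cc2OC)=C1 | intermediate
16 | 3-[2,6-dimethoxy-4-(2,4,6-trimethoxyphenoxy)phenoxy]-2-[3,5-dimethoxy-4-(3,4,5-trimethoxyphenoxy)phenoxy]-5-methoxyphenol | COc1cc(O)c(Oc2cc(OC)c(Oc3cc(OC)c(OC)c(OC)c3)c(OC)c2)c(Oc2c(OC)cc(Oc3c(OC)cc(OC)cc3OC)cc2OC)c1 | intermediate
17 | CNP0227069.0, 2-{4-[2-(3,5-dihydroxy-4-(3,4,5-trihydroxyphenoxy)phenoxy)-3,5-dihydroxyphenoxy]-3,5-dihydroxyphenoxy}benzene-1,3,5-triol (achiral) | Oc1cc(O)c(Oc2cc(O)c(Oc3cc(O)cc(O)c3Oc3cc(O)c(Oc4cc(O)c(O)c(O)c4)c(O)c3)c(O)c2)c(O)c1 | target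

Total step count: 9. Longest linear sequence: 7 (steps 3 to 9, from 6 and 7).

**Steps most likely to fail**

Step 8. The rhodium carbenoid may be consumed before 5 reaches it: by Wolff-type ring contraction, by attack of a methoxy oxygen of ring B on the carbenoid carbon (six-membered oxonium ylide, then loss of the methyl group to a dibenzo-1,4-dioxin), or by attack through the ring carbons ortho to the hydroxyl of 5. The fallback uses known chemistry with the polarity reversed; it sets out from 10 and comes back to the route at 17. SNAr of 10 on 2-fluoro-4,6-dimethoxybenzaldehyde F1 (Cs2CO3, DMF, 100 °C) would give 2-[2,6-dimethoxy-4-(2,4,6-trimethoxyphenoxy)phenoxy]-4,6-dimethoxybenzaldehyde F2. Dakin oxidation under the conditions of step 4 would give 2-[2,6-dimethoxy-4-(2,4,6-trimethoxyphenoxy)phenoxy]-4,6-dimethoxyphenol F3. Chan–Lam coupling of 4-bromo-2,6-dimethoxyphenol F4 with 2 under the conditions of step 1 would give 5-bromo-1,3-dimethoxy-2-(3,4,5-trimethoxyphenoxy)benzene F5. Ullmann coupling of F3 with F5 (CuI, picolinic acid, K3PO4, DMSO, 110 °C, Ar) would give 1-[2,6-dimethoxy-4-(2,4,6-trimethoxyphenoxy)phenoxy]-2-[3,5-dimethoxy-4-(3,4,5-trimethoxyphenoxy)phenoxy]-3,5-dimethoxybenzene F6, which BBr3 under the conditions of step 9 would convert into 17.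

Step 7. The free, very electron-rich aminophenol 14 may be oxidised by air or by the nitrosating agent to a quinone imine, or nitrosated on carbon, instead of being diazotised on nitrogen; the amine may also slow the hydrogenolysis of the benzyl ether. The fallback never liberates the free amine and frees the phenol by substitution instead of hydrogenolysis; it sets out from 12 and comes back at 15. Hydroxide SNAr on 12 (KOH, DMSO–H2O, 60 °C) would give 3-[2,6-dimethoxy-4-(2,4,6-trimethoxyphenoxy)phenoxy]-5-methoxy-2-nitrophenol F7. Reduction with SnCl2·2H2O in ethanolic HCl would give 2-amino-3-[2,6-dimethoxy-4-(2,4,6-trimethoxyphenoxy)phenoxy]-5-methoxyphenol hydrochloride F8. Diazotisation of this salt in the same acidic medium (NaNO2, 0 °C), then buffering with NaOAc, would give 15.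

Step 3. Copper may oxidise the electron-rich phenol 6 to a quinone, and C–O bond formation at the di-ortho-substituted oxygen may be so slow that reduction of the bromide 7 wins. The fallback replaces the copper coupling by an uncatalysed addition–elimination; it sets out from 6 and comes back at 8. SNAr of 6 on 4-fluoro-2,6-dimethoxybenzaldehyde F9 (Cs2CO3, DMF, 110 °C, Ar), whose fluoride is para to the formyl group and flanked only by hydrogens, would give 8.

**Further compounds**
F1 | step 8 | 2-fluoro-4,6-dimethoxybenzaldehyde | O=Cc1c(F)cc(OC)cc1OC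
F2 | step 8 | 2-[2,6-dimethoxy-4-(2,4,6-trimethoxyphenoxy)phenoxy]-4,6-dimethoxybenzaldehyde | O=Cc1c(OC)cc(OC)cc1Oc1c(OC)cc(Oc2c(OC)cc(OC)cc2OC)cc1OC
F3 | step 8 | 2-[2,6-dimethoxy-4-(2,4,6-trimethoxyphenoxy)phenoxy]-4,6-dimethoxyphenol | Oc1c(OC)cc(OC)cc1Oc1c(OC)cc(Oc2c(OC)cc(OC)cc2OC)cc1OC
F4 | step 8 | 4-bromo-2,6-dimethoxyphenol | Oc1c(OC)cc(Br)cc1OC
F5 | step 8 | 5-bromo-1,3-dimethoxy-2-(3,4,5-trimethoxyphenoxy)benzene | COc1cc(Br)cc(OC)c1Oc1cc(OC)c(OC)c(OC)c1
F6 | step 8 | 1-[2,6-dimethoxy-4-(2,4,6-trimethoxyphenoxy)phenoxy]-2-[3,5-dimethoxy-4-(3,4,5-trimethoxyphenoxy)phenoxy]-3,5-dimethoxybenzene | COc1cc(OC)c(Oc2cc(OC)c(Oc3cc(OC)c(OC)c(OC)c3)c(OC)c2)c(Oc2c(OC)cc(Oc3c(OC)cc(OC)cc3OC)cc2OC)c1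
F7 | step 7 | 3-[2,6-dimethoxy-4-(2,4,6-trimethoxyphenoxy)phenoxy]-5-methoxy-2-nitrophenol | COc1cc(O)c([N+](=O)[O-])c(Oc2c(OC)cc(Oc3c(OC)cc(OC)cc3OC)cc2OC)c1
F8 | step 7 | 2-amino-3-[2,6-dimethoxy-4-(2,4,6-trimethoxyphenoxy)phenoxy]-5-methoxyphenol hydrochloride | COc1cc(O)c([NH3+])c(Oc2c(OC)cc(Oc3c(OC)cc(OC)cc3OC)cc2OC)c1.[Cl-]
F9 | step 3 | 4-fluoro-2,6-dimethoxybenzaldehyde | COc1cc(F)cc(OC)c1C=O
A1 | direct plan | methyl 2-[3,5-bis(benzyloxy)-4-(methoxymethoxy)phenoxy]acetate | COC(=O)COc1cc(OCc2ccccc2)c(OCOC)c(OCc2ccccc2)c1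
A2 | direct plan | 2,6-bis(benzyloxy)-4-[2,4,6-tris(benzyloxy)phenoxy]phenol | Oc1c(OCc2ccccc2)cc(Oc2c(OCc3ccccc3)cc(OCc3ccccc3)cc2OCc2ccccc2)cc1OCc1ccccc1
A3 | direct plan | 2,4-bis(benzyloxy)-6-{2,6-bis(benzyloxy)-4-[2,4,6-tris(benzyloxy)phenoxy]phenoxy}phenol | Oc1c(OCc2ccccc2)cc(OCc2ccccc2)cc1Oc1c(OCc2ccccc2)cc(Oc2c(OCc3ccccc3)cc(OCc3ccccc3)cc2OCc2ccccc2)cc1OCc1ccccc1
A4 | direct plan | 1,3-bis(benzyloxy)-5-iodo-2-[3,4,5-tris(benzyloxy)phenoxy]benzene | Ic1cc(OCc2ccccc2)c(Oc2cc(OCc3ccccc3)c(OCc3ccccc3)c(OCc3ccccc3)c2)c(OCc2ccccc2)c1
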